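The readings are simulated with made-up constants; noise was put on by code.

I chose to count chains by the initiator and to draw one curve for each of the two flasks, south-east and north: the fraction F of the charged free monomer that stands in chains.

| flask | free monomer | transfer agent | initiator | remark | time |
|---|---|---|---|---|---|
| amber | 10 mM (fed, over 2.5 d) | 0.10 mM | 25 µM | run made earlier; the fed solution adds 0.50 times the starting volume |  |
| teal | 10 mM (fed, over 2.5 d) | 0.10 mM | 38 µM | run made earlier; the fed solution adds 0.50 times the starting volume |  |
| south-east | 10 mM (fed, over 2.5 d) | 0.100 mM | 50 µM | the fed solution adds 0.50 times the starting volume | 8.0 d |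
| north | 10 mM (fed, over 10 d) | 0.100 mM | 50 µM | the fed solution adds 0.50 times the starting volume | 8.0 d |

- amber (time / d: monomer in chains / %, free monomer / %): 0.417: 0, 20; 1.25: 1, 48; 2.00: 7, 70; 3.00: 15, 80; 5.00: 31, 69
- teal (time / d: monomer in chains / %, free monomer / %): 0.417: 0, 16; 1.25: 4, 48; 2.00: 12, 70; 3.00: 25, 75; 5.00: 44, 57

(readings scatter by 1.5 percentage points)

- charges are per starting volume, the dose included; the dosed solution carries all of it
- the average divides the monomer in chains by the number of chains begun, living and dead together
- the analysis behind the earlier runs scatters by 1.5 percentage points, standard deviation
- percentages count the whole charge, also what has not yet gone in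
- the earlier runs do not show the number of chains; that part of a forecast is a guess

- which of the two ends with the longer chains by the average number of monomer units in a chain (chains begun, living or dead) ("neither" if they lie within 10%) (south-east / north / neither)
- average number of monomer units in a chain (chains begun, living or dead) at the end, south-east
- average number of monomer units in a chain (chains begun, living or dead) at the end, north

From 2.00 d to 5.00 d I divided the slope of monomer in chains by the mean free monomer of the three readings. This gave a pseudo-first-order constant k as a reading, with the scatter of those readings:

k(amber) = 0.110 d⁻¹
k(teal) = 0.158 d⁻¹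

Their ratio, 1.44, lay close to the initiator ratio, 1.52. So I took the growing ends as already formed and guessed one chain begun per initiator, since the runs show no chain count. The length then has a ceiling, Λ, the free monomer charged over the initiator charged, and the average length is ΛF:

Λ = 200
k at 50 µM = 0.214 d⁻¹

With τ the dosing time, F during the feed is

F = t/τ − (1 − e^(−kt))/(kτ)

My south-east curve started flat, as amber's 0% at 0.417 d did, and reached its knee at 2.5 d with F = 22.5%. Free monomer then decayed with k, crossed monomer in chains at 4.55 d, and stood at F = 76.1% by 8.0 d, on its way to the whole charge. My north curve was still being fed at 8.0 d, with 80.0% of the charge gone in; the same formula, written as that share times 1 − (1 − e^(−kt))/(kt), gave F = 41.7%. I therefore expected 152 for south-east, longer than 83.4 for north.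

The forecast also said south-east, but with 58 and 33, counting “0.10 mM transfer agent plus a guessed 0.02 mM from initiator, about 0.12 mM”; on that count it differed from my 0.05 mM.

The flask gave south-east, with 140 and 77.4.

    free monomer + initiator → living end + monomer in chains (k = 0.00710 M⁻¹ s⁻¹)
    living end + transfer agent → dead chain (kL = 0.0150 M⁻¹ s⁻¹)
    free monomer + living end → monomer in chains + living end, rate k3*[living end]*[free monomer] (k = 0.0860 M⁻¹ s⁻¹)

At 8.00 d, south-east held 70.2% in chains with 0% of its initiator left, and Λ times that share is 140. The neighbour of north with 0.12 mM of initiator has Λ = 83.3. It held 58.7% in chains at 8.00 d, with 0.197% of its initiator left, so ΛF is 48.9, and its average length was 49.0.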